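## The problem

Target 10 is (1R,2S,5R,6S)-2,6-bis(4-hydroxy-3-methoxyphenyl)-3,7-dioxabicyclo[3.3.0]octane-1,5-diol. Ring A (C1–C2–O3–C4–C5) and ring B (C5–C6–O7–C8–C1) are tetrahydrofurans cis-fused along C1–C5, and a twofold axis runs through the midpoint of that bond.

The hardest feature is the C1–C5 bond. It joins two fully substituted carbinol carbons, and each of them carries two more oxygenated carbons. Any carbonyl, ketyl or carbanion placed at C1 or C5 therefore has an oxygen leaving group beside it, and the bond is crowded.

C1 and C5 must have like configuration (R,R). Only that pair can be cis-fused, and it cannot be corrected once set. C2 and C6 carry their aryl groups exo, cis to the neighbouring bridgehead OH. A benzylic centre can steer the creation of its bridgehead neighbour, and the bridgeheads can later steer the benzylic centres.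

C2–O3 and C6–O7 are benzylic ethers para to free phenols:
- Acid re-ionises them, which leads to epimerisation to endo isomers or Friedel–Crafts closure onto the other arene.
- Hydrogenolysis cleaves them.
- Oxidants attack the guaiacyl rings.
- A quinone methide that bears a CH2O– arm can expel formaldehyde.

The feature that makes the key step possible is this same lability combined with the topology. C2 and C8 both hang on C1, and C6 and C4 both hang on C5. O7 could therefore equally bridge C8 and C2, and O3 could bridge C4 and C6, as two oxetanes. Target 10 is thus the strain-free constitutional isomer of the pinacol dimer of a 2-aryloxetan-3-one.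

## Retrosynthesis

**10 ⇒ 9 ⇒ 8 (stored as 7).** The bonds cut are C2–O3 and C6–O7. Of the four ring C–O bonds, these two are made heterolytically labile by the para-phenol. They can therefore be formed last, without a leaving group and under very mild conditions. Cutting C4–O3 and C8–O7 instead would need activated primary carbons and would fix the benzylic configuration beforehand. The cut gives the bis(quinone methide) 9, which cannot be stored. Reconnecting each freed hydroxyl to the benzylic carbon of its own half (O7 to C2, O3 to C6) gives the bis(oxetane) 8. Compound 8 is an isomer of 10 and is kept as its dipivalate 7. Compound 8 has no fused ring and falls into two identical halves. The forward reaction must ionise only the strained ethers, close two five-membered rings, and place both aryl groups exo.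

**7 ⇒ 6 + 6.** The bond cut is C1–C5, the pinacol retron on the twofold axis. It halves the molecule and makes the crowded bond and both bridgehead stereocentres in one operation. The neighbouring cuts, C1–C2 and C5–C6, would need two successive α-oxy carbanions next to a growing quaternary centre. The oxetan-3-one 6 has a single stereocentre. Its small tied-back ring eases the coupling, and its C2 aryl group shields one face of the carbonyl. Its flat ring also holds both α C–O bonds in the nodal plane of the ketyl, so they cannot be expelled. The forward reaction must couple ketyl with ketyl, anti to the aryl group on both partners.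

**6 ⇒ 5.** The bonds cut are the oxetane CH2–O bond (C8–O7) and the carbonyl C=O. Both are traced to a terminal alkyne through an α-oxo gold carbene and O–H insertion. This builds the strained ring in one step from a secondary propargylic alcohol. A Williamson route would need a differentiated triol and a later oxidation. Precursor 5 is acyclic. The forward reaction must leave the carbinol stereocentre untouched.

**5 ⇒ 4 ⇒ 2 + 3, and 2 ⇒ 1.** The bond cut is carbinol carbon to alkyne carbon. A catalytic enantioselective alkynylation of aldehyde 2 with silylacetylene 3 sets the only stereocentre that a reagent introduces in the whole route. The pivalate put on vanillin 1 turns the para-donor off, so all benzylic C–O bonds stay locked until the last step.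

## Roads not taken

**Alternative 1:** (the most obvious) This route cuts C4–O3 and C8–O7 and traces both bridgehead oxygens to epoxides. The forward key step is a hydroxyl-directed double epoxidation of the diene diol A1 to the bis(epoxide) A2. Each benzylic hydroxyl then attacks the CH2 terminus of the epoxide of the other half.
- A1 needs an enantioselective carbinol synthesis, conversion into a 2-halo or 2-metallo allylic alcohol, and a vinyl–vinyl homocoupling, so the C1–C5 bond costs several functional-group steps.
- Both bridgeheads then depend on acyclic induction in two successive epoxidations of a twisted diene, with three possible bis(epoxides).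
- Each closure holds both epoxide carbons in the new ring (5-endo mode).

The chosen plan sets C1 and C5 in the step that makes the C1–C5 bond, under control of a rigid ring, and is shorter.

**Alternative 2:** This route makes the same C1–C5 cut on open-chain halves. The forward key step is SmI2 coupling of two molecules of the ketone A3, followed by desilylation and closure of both rings.
- In A3 both α C–O bonds can rotate into overlap with the ketyl, so reductive α-deoxygenation competes with coupling.
- The freely rotating benzylic centre gives little facial bias, so like and unlike bridgehead pairs are both expected, and only the like pair can be cis-fused.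
- The ring closure then needs acid on unstrained benzylic alcohols, under which 10 itself epimerises.

The oxetanone 6 removes all three problems by geometry and strain.

**Alternative 3:** This route cuts C1–C2 and C5–C6 and reads C1(OH)–C5(OH) as tartaric acid. The forward key step is a double aldol–lactonisation of the tartrate acetonide A4 with two aldehyde molecules to give the propellane bis(lactone) A5, followed by reduction of both lactones to ethers.
- A4 maps onto 10 only if both additions occur with retention, syn to the neighbouring ester, and nothing in the structure enforces that.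
- Each enolate has a β-alkoxy leaving group.
- The second C–C bond is made next to a quaternary carbon.
- The two lactone-to-ether reductions add redox steps in the presence of benzylic C–O bonds.

The chosen plan needs no adjustment of oxidation level after the skeleton is made.

Key step: step 6

Assumption: the (S,S) antipode of ProPhenol is taken to deliver the alkynyl group to the face of 2 that gives 4 as drawn. If the sense proves opposite, the equally available (R,R) ligand is used and nothing else changes.

## Route

Step 1
Reactants: 1 vanillin
Product: 2 4-formyl-2-methoxyphenyl pivalate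
Conditions: PivCl, Et3N, DMAP (cat.), CH2Cl2, 0 °C to rt
Reagents that add atoms: pivaloyl chloride, CC(C)(C)C(=O)Cl
Why: Phenol acylation; the hindered, electron-withdrawing ester switches off the para-donor, so the benzylic C–O bonds made later stay intact until step 6, and it resists organozinc, fluoride, gold and SmI2.

Step 2
Reactants: 2 4-formyl-2-methoxyphenyl pivalate; 3 (trimethylsilyl)acetylene
Product: 4 4-[(1R)-1-hydroxy-3-(trimethylsilyl)prop-2-yn-1-yl]-2-methoxyphenyl pivalate
Conditions: Me2Zn, (S,S)-ProPhenol (20 mol %), Ph3PO (40 mol %), toluene, 0 °C; then 1 M aq. HCl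
Reagents that add atoms: none
Why: Catalytic enantioselective alkynylation of an aryl aldehyde by an alkynylzinc formed in situ on a dinuclear zinc–ProPhenol catalyst, which selects the aldehyde face and sets the only reagent-controlled stereocentre of the route. Dialkylzinc does not attack the hindered aryl pivalate.

Step 3
Reactants: 4 4-[(1R)-1-hydroxy-3-(trimethylsilyl)prop-2-yn-1-yl]-2-methoxyphenyl pivalate
Product: 5 4-[(1S)-1-hydroxyprop-2-yn-1-yl]-2-methoxyphenyl pivalate
Conditions: Bu4NF, AcOH, THF, 0 °C
Reagents that add atoms: none
Why: Fluoride protodesilylation of an alkynylsilane, with the acetic acid buffer suppressing pivaloyl transfer. The stereocentre is not involved, and the descriptor changes from R to S only because ethynyl ranks below aryl whereas silylethynyl ranks above it.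

Step 4
Reactants: 5 4-[(1S)-1-hydroxyprop-2-yn-1-yl]-2-methoxyphenyl pivalate
Product: 6 2-methoxy-4-[(2R)-3-oxooxetan-2-yl]phenyl pivalate
Conditions: BrettPhosAuNTf2 (5 mol %), 2,6-dibromopyridine N-oxide, ClCH2CH2Cl, rt
Reagents that add atoms: 2,6-dibromopyridine N-oxide, [O-][n+]1c(Br)cccc1Br
Why: Gold-catalysed alkyne oxidation of a secondary propargylic alcohol: the N-oxide adds to the internal alkyne carbon, loss of the pyridine leaves an α-oxo gold carbene at the terminal carbon, and intramolecular O–H insertion closes the oxetan-3-one. The carbinol C–H and C–O bonds are untouched, so the configuration is retained (S becomes R only because the new carbonyl carbon outranks the arene). The weakly basic pyridine by-product needs no acid additive, and the pivalate keeps the arene and the benzylic position deactivated.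

Step 5
Reactants: 6 2-methoxy-4-[(2R)-3-oxooxetan-2-yl]phenyl pivalate (two molecules)
Product: 7 (2R,2'R,3R,3'R)-2,2'-bis[3-methoxy-4-(pivaloyloxy)phenyl]-3,3'-bioxetane-3,3'-diol
Conditions: SmI2, THF, -20 °C to rt, no proton source; then aq. NaHCO3
Reagents that add atoms: none
Why: Pinacol homocoupling of an aliphatic ketone with SmI2, known for open-chain ketones and cyclobutanones; the strained, inductively activated carbonyl accepts an electron readily, and the flat ring keeps both α C–O bonds in the nodal plane of the ketyl, so α-deoxygenation has no orbital overlap. Each ketyl carbon bonds on the face anti to its own aryl group, so two (R)-ketones give the twofold-symmetric (3R,3'R) diol with OH cis to aryl. Coupling of an (R)- with a residual (S)-ketone gives a separable diastereomer, which raises the enantiomeric purity of 7 (Horeau principle).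

Step 6
Reactants: 7 (2R,2'R,3R,3'R)-2,2'-bis[3-methoxy-4-(pivaloyloxy)phenyl]-3,3'-bioxetane-3,3'-diol
Product: 10 (1R,2S,5R,6S)-2,6-bis(4-hydroxy-3-methoxyphenyl)-3,7-dioxabicyclo[3.3.0]octane-1,5-diol, via bis(phenol) bis(oxetane) 8 (not isolated), via bis(quinone methide) 9 (not isolated)
Conditions: NaOMe (25 wt % in MeOH, 2.2 equiv), THF, -20 °C; AcOH (2.2 equiv); evaporation at 0 °C; (CF3)2CHOH/CH2Cl2 1:4, 0 °C to rt
Reagents that add atoms: none
Why: Proposed new method: cold methoxide removes both pivalates, and in the freed bis(phenol) 8 each benzylic oxetane bond (C2–O7 and C6–O3 in the numbering of 10) is para to a strong donor and carries the ring strain of an oxetane (about 25 kcal/mol), so hydrogen-bond activation by (CF3)2CHOH should ionise it to the quinone methide (9 once both have opened, or its O-protonated form) while the oxygen stays on its CH2 group as a primary alcohol. The closest known reaction types are the acid-promoted intramolecular opening of oxetanes by oxygen nucleophiles to tetrahydrofurans, the 1,6-addition of alcohols to p-quinone methides and the spontaneous double closure of the bis(quinone methide) formed in the oxidative coupling of coniferyl alcohol; what is new is the exchange of ether partners between two oxetanes. Ring A closes by 5-exo-trig addition of the C4 hydroxyl to C2 and ring B by 5-exo-trig addition of the C8 hydroxyl to C6. Return of a hydroxyl to its own benzylic carbon (4-exo) or attack by a tertiary hydroxyl only regenerates a strained and equally labile benzylic ether, so these paths are reversible and drain into 10. C1 and C5 are not touched, and their like (R,R) configuration places each CH2OH arm cis to the quinone methide of the other half, which permits only the cis-fused bicycle. C2 and C6 are set anew under control of C1 and C5: allylic 1,3-strain puts the smallest group on the bridgehead carbon (OH) in the plane of the quinone methide, the tethered oxygen adds from the side of the other bridgehead, and the aryl group ends cis to the adjacent OH, that is exo (2S,6S). Direct attack of the neighbouring oxetane oxygen on C2 or C6 with inversion (5-exo-tet) leads from (2R,2'R)-8 to the same configuration, so the stepwise and the concerted channels converge. The step needs discrimination between strained and unstrained p-hydroxybenzyl ethers, which the strain difference secures, and it needs the absence of alkoxide and external nucleophiles, which the buffered non-nucleophilic medium secures, so neither epimerisation of 10 nor retro-aldol loss of formaldehyde from the quinone methide should compete.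

## Compound list

1 | vanillin | O=Cc1ccc(O)c(OC)c1 | starting material
2 | 4-formyl-2-methoxyphenyl pivalate | O=Cc1ccc(OC(=O)C(C)(C)C)c(OC)c1 | intermediate
3 | (trimethylsilyl)acetylene | C#C[Si](C)(C)C | starting material
4 | 4-[(1R)-1-hydroxy-3-(trimethylsilyl)prop-2-yn-1-yl]-2-methoxyphenyl pivalate | C[Si](C)(C)C#C[C@H](O)c1ccc(OC(=O)C(C)(C)C)c(OC)c1 | intermediate
5 | 4-[(1S)-1-hydroxyprop-2-yn-1-yl]-2-methoxyphenyl pivalate | C#C[C@H](O)c1ccc(OC(=O)C(C)(C)C)c(OC)c1 | intermediate
6 | 2-methoxy-4-[(2R)-3-oxooxetan-2-yl]phenyl pivalate | O=C1CO[C@@H]1c2ccc(OC(=O)C(C)(C)C)c(OC)c2 | intermediate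
7 | (2R,2'R,3R,3'R)-2,2'-bis[3-methoxy-4-(pivaloyloxy)phenyl]-3,3'-bioxetane-3,3'-diol | O[C@@]1(CO[C@@H]1c2ccc(OC(=O)C(C)(C)C)c(OC)c2)[C@@]3(O)CO[C@@H]3c4ccc(OC(=O)C(C)(C)C)c(OC)c4 | intermediate
8 | (2R,2'R,3R,3'R)-2,2'-bis(4-hydroxy-3-methoxyphenyl)-3,3'-bioxetane-3,3'-diol | O[C@@]1(CO[C@@H]1c2ccc(O)c(OC)c2)[C@@]3(O)CO[C@@H]3c4ccc(O)c(OC)c4 | intermediate
9 | 4,4'-[(2S,3S)-2,3-dihydroxy-2,3-bis(hydroxymethyl)butane-1,4-diylidene]bis(2-methoxycyclohexa-2,5-dien-1-one), exocyclic alkene geometry open | OC[C@@](O)(C=C1C=CC(=O)C(OC)=C1)[C@@](O)(CO)C=C2C=CC(=O)C(OC)=C2 | intermediate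
10 | (1R,2S,5R,6S)-2,6-bis(4-hydroxy-3-methoxyphenyl)-3,7-dioxabicyclo[3.3.0]octane-1,5-diol | COc1cc([C@@H]2OC[C@@]3(O)[C@H](c4ccc(O)c(OC)c4)OC[C@@]23O)ccc1O | target

## Step count and least certain steps

Total step count: 6. Longest linear sequence: 6 steps (1 to 10).

**Step 6 (key step, new method).** The quinone methide may be intercepted before the second oxetane has opened. Possible interceptors are residual methanol or acetate, or the other arene (Friedel–Crafts closure to an aryltetralin). Kinetic control may also be lost, so that the finished benzylic ethers re-ionise and epimerise. Both failures arise because the first quinone methide has no five-ring-forming hydroxyl until its partner ring opens.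

The fallback uses known chemistry only and sets out from 7.
- Acid-catalysed hydrolysis of both oxetanes (cat. H2SO4, aqueous dioxane) gives the hexol dipivalate F1 with the benzylic configuration left open. Attack of water at either oxetane carbon gives the same 1,3-diol.
- NaOMe in MeOH frees the hexol bis(phenol) F2.
- Me3SiBr converts the two p-hydroxybenzylic alcohols into the benzylic dibromide F3.
- A wash with aqueous NaHCO3, the standard entry to guaiacyl quinone methides, eliminates HBr.

The route is rejoined at 9, which closes to 10 under the same allylic-strain control.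

**Step 5.** Hydrogen abstraction from the solvent or a second electron transfer may reduce the carbonyl before two ketyls meet. Facial bias may also be incomplete, which gives unsymmetrical dimers that cannot be cis-fused.

The fallback sets both bridgeheads at once from one face of an alkene. It sets out from 2.
- The antipodal ligand in step 2, followed by steps 3 and 4, gives the (S)-silylalkynyl carbinol F4, the (R)-ethynyl carbinol F5 and the (S)-oxetanone F6.
- McMurry coupling (TiCl4, Zn, pyridine, THF) gives the (E)-bi(oxetanylidene) F7, in which both aryl groups lie on the same face.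
- OsO4/NMO dihydroxylation from the open face gives the trans-configured diol dipivalate F8, with bridgeheads R,R and OH trans to aryl.
- Cold NaOMe gives the trans-configured bis(phenol) F9.

F9 ionises under the conditions of step 6, where only the quinone methide channel is productive. The route is rejoined at 9.

**Step 4.** The α-oxo gold carbene may be trapped by the methoxy-activated arene or by the hydroxyl of a second molecule instead of closing the strained ring. The benzylic propargylic alcohol may also ionise on the cationic gold centre.

The fallback closes the ring by substitution instead of carbene insertion. It sets out from 5.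
- NBS with AgNO3 (cat.) gives the bromoalkyne F10.
- Hydration of the haloalkyne (XPhosAuNTf2, H2O, ClCH2CH2Cl) gives the α-bromo ketone F11.
- Ag2O-assisted intramolecular Williamson closure (4-exo-tet) rejoins the route at 6.

**Step 2.** Face selection by the catalyst may be insufficient for this ester-bearing aldehyde, or the pivaloyl group may slowly transfer to the zinc alkoxide.

The fallback sets the stereocentre by reduction instead of addition. It sets out from 2.
- Ethynylmagnesium bromide at -78 °C gives the racemic ethynyl carbinol F12.
- MnO2 gives the ynone F13.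
- Midland reduction with (R)-Alpine-Borane, with the linear alkynyl group acting as the small substituent, rejoins the route at 5 and bypasses 4.

## Further compounds

F1 | step 6 | (2R,3R)-2,3-bis(hydroxymethyl)-1,4-bis[3-methoxy-4-(pivaloyloxy)phenyl]butane-1,2,3,4-tetraol, benzylic centres open | OC[C@@](O)(C(O)c1ccc(OC(=O)C(C)(C)C)c(OC)c1)[C@@](O)(CO)C(O)c2ccc(OC(=O)C(C)(C)C)c(OC)c2
F2 | step 6 | (2R,3R)-1,4-bis(4-hydroxy-3-methoxyphenyl)-2,3-bis(hydroxymethyl)butane-1,2,3,4-tetraol, benzylic centres open | OC[C@@](O)(C(O)c1ccc(O)c(OC)c1)[C@@](O)(CO)C(O)c2ccc(O)c(OC)c2
F3 | step 6 | 2,3-bis[bromo(4-hydroxy-3-methoxyphenyl)methyl]butane-1,2,3,4-tetraol, bridgehead carbons as in F2, benzylic centres open | OC[C@@](O)(C(Br)c1ccc(O)c(OC)c1)[C@@](O)(CO)C(Br)c2ccc(O)c(OC)c2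
F4 | step 5 | 4-[(1S)-1-hydroxy-3-(trimethylsilyl)prop-2-yn-1-yl]-2-methoxyphenyl pivalate | C[Si](C)(C)C#C[C@@H](O)c1ccc(OC(=O)C(C)(C)C)c(OC)c1
F5 | step 5 | 4-[(1R)-1-hydroxyprop-2-yn-1-yl]-2-methoxyphenyl pivalate | C#C[C@@H](O)c1ccc(OC(=O)C(C)(C)C)c(OC)c1
F6 | step 5 | 2-methoxy-4-[(2S)-3-oxooxetan-2-yl]phenyl pivalate | O=C1CO[C@H]1c2ccc(OC(=O)C(C)(C)C)c(OC)c2
F7 | step 5 | (E,2S,2'S)-2,2'-bis[3-methoxy-4-(pivaloyloxy)phenyl]-3,3'-bi(oxetanylidene) | CC(C)(C)C(=O)Oc1ccc(cc1OC)[C@@H]2OC/C2=C3/CO[C@H]3c4ccc(OC(=O)C(C)(C)C)c(OC)c4
F8 | step 5 | (2S,2'S,3R,3'R)-2,2'-bis[3-methoxy-4-(pivaloyloxy)phenyl]-3,3'-bioxetane-3,3'-diol | O[C@@]1(CO[C@H]1c2ccc(OC(=O)C(C)(C)C)c(OC)c2)[C@@]3(O)CO[C@H]3c4ccc(OC(=O)C(C)(C)C)c(OC)c4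
F9 | step 5 | (2S,2'S,3R,3'R)-2,2'-bis(4-hydroxy-3-methoxyphenyl)-3,3'-bioxetane-3,3'-diol | O[C@@]1(CO[C@H]1c2ccc(O)c(OC)c2)[C@@]3(O)CO[C@H]3c4ccc(O)c(OC)c4
F10 | step 4 | 4-[(1R)-3-bromo-1-hydroxyprop-2-yn-1-yl]-2-methoxyphenyl pivalate | BrC#C[C@H](O)c1ccc(OC(=O)C(C)(C)C)c(OC)c1
F11 | step 4 | 4-[(1R)-3-bromo-1-hydroxy-2-oxopropyl]-2-methoxyphenyl pivalate | BrCC(=O)[C@H](O)c1ccc(OC(=O)C(C)(C)C)c(OC)c1
F12 | step 2 | racemic 4-(1-hydroxyprop-2-yn-1-yl)-2-methoxyphenyl pivalate | C#CC(O)c1ccc(OC(=O)C(C)(C)C)c(OC)c1
F13 | step 2 | 2-methoxy-4-(prop-2-ynoyl)phenyl pivalate | C#CC(=O)c1ccc(OC(=O)C(C)(C)C)c(OC)c1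
A1 | alternative 1 | (1S,4S)-1,4-bis[3-methoxy-4-(pivaloyloxy)phenyl]-2,3-dimethylidenebutane-1,4-diol | O[C@@H](c1ccc(OC(=O)C(C)(C)C)c(OC)c1)C(=C)C(=C)[C@@H](O)c2ccc(OC(=O)C(C)(C)C)c(OC)c2
A2 | alternative 1 | (S,S)-[(2R,2'R)-2,2'-bioxirane-2,2'-diyl]bis{[3-methoxy-4-(pivaloyloxy)phenyl]methanol} | O[C@@H](c1ccc(OC(=O)C(C)(C)C)c(OC)c1)[C@]2(CO2)[C@@]3(CO3)[C@@H](O)c4ccc(OC(=O)C(C)(C)C)c(OC)c4
A3 | alternative 2 | 4-[(1R)-1,3-bis(tert-butyldimethylsilyloxy)-2-oxopropyl]-2-methoxyphenyl pivalate | CC(C)(C)[Si](C)(C)OCC(=O)[C@H](O[Si](C)(C)C(C)(C)C)c1ccc(OC(=O)C(C)(C)C)c(OC)c1
A4 | alternative 3 | dimethyl (4R,5R)-2,2-dimethyl-1,3-dioxolane-4,5-dicarboxylate | COC(=O)[C@@H]1OC(C)(C)O[C@H]1C(=O)OC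
A5 | alternative 3 | 1,5-O-isopropylidene-2,6-bis(4-benzyloxy-3-methoxyphenyl)-1,5-dihydroxy-3,7-dioxabicyclo[3.3.0]octane-4,8-dione, configured as 10 | CC1(C)O[C@@]23C(=O)O[C@@H](c4ccc(OCc5ccccc5)c(OC)c4)[C@]2(O1)C(=O)O[C@H]3c6ccc(OCc7ccccc7)c(OC)c6
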